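## Retrosynthetic overview

1. Ring C (pyranone) is closed last by C–O cyclodehydration of a 1,3-diketone, made by Claisen condensation of 2',4',6'-trihydroxyacetophenone (ring A) with a fully functionalised ring B methyl ester.
2. The dihydrofuran aryl-O–C2 bond comes from a stereoinvertive 5-exo opening of a threo epoxy alcohol by a phenoxide; the phenoxide is unmasked by aromatic Claisen rearrangement of an O-(1,1-dimethylallyl) ether, which also delivers the prenyl group.
3. The epoxy alcohol comes from a one-flask asymmetric isobutenylzinc addition / alkoxide-directed epoxidation of the aryl-ether aldehyde (sets C3, then the epoxide carbon).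
4. The aryl ether comes from methyl 3-formyl-4-hydroxybenzoate by copper-catalysed propargylation and semi-hydrogenation.
5. Ring order: benzene ring B (bought) → oxirane → dihydrofuran → pyranone ring C fused to bought ring A.

Assumption: the target SMILES is read as the trans-(2S,3S) diol, and (−)-MIB is taken to direct addition to the Si face of aryl aldehydes as with benzaldehyde, so (+)-MIB is used for the Re-face addition needed here (the antipode is used if the sense proves opposite).

## Route

Step 1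
Reactants: 1 methyl 3-formyl-4-hydroxybenzoate; 2 3-chloro-3-methylbut-1-yne
Product: 3 methyl 3-formyl-4-[(2-methylbut-3-yn-2-yl)oxy]benzoate
Conditions: 2 (1.4 equiv), DBU (1.5 equiv), CuCl2·2H2O (1 mol%), MeCN, 0 °C to rt
Reagents that add atoms: none
Why: Copper-catalysed propargylic etherification (copper acetylide/allenylidene-type intermediate) puts the tertiary propargyl group on the acidic phenol oxygen without elimination; no stereocenter is formed.

Step 2
Reactants: 3 methyl 3-formyl-4-[(2-methylbut-3-yn-2-yl)oxy]benzoate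
Product: 4 methyl 3-formyl-4-[(2-methylbut-3-en-2-yl)oxy]benzoate
Conditions: H2 (1 atm), Pd/CaCO3–Pb(OAc)2 (Lindlar catalyst), quinoline, EtOAc, 0 °C to rt (kept below 30 °C)
Reagents that add atoms: none
Why: Lindlar semi-hydrogenation stops at the terminal alkene and leaves aldehyde and ester alone; keeping the ether cool avoids a premature Claisen shift.

Step 3
Reactants: 4 methyl 3-formyl-4-[(2-methylbut-3-en-2-yl)oxy]benzoate
Product: 6 methyl 3-[(S)-[(2R)-3,3-dimethyloxiran-2-yl](hydroxy)methyl]-4-[(2-methylbut-3-en-2-yl)oxy]benzoate, via zinc (R)-allylic alkoxide 5 (not isolated)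
Conditions: (Me2C=CH)2Zn (1.5 equiv; from Me2C=CHMgBr + ZnCl2, MgBrCl removed with 1,4-dioxane, solvent changed to toluene), (+)-MIB [(2R)-3-exo-morpholinoisoborneol] (5 mol%), toluene, 0 °C; then t-BuOOH (3 equiv, decane), Ti(OiPr)4 (20 mol%), −20 to 0 °C; aq. NaHCO3/Na2S2O3
Reagents that add atoms: bis(2-methylprop-1-en-1-yl)zinc, CC(C)=C[Zn]C=C(C)C (made in the flask from 2-methylprop-1-en-1-ylmagnesium bromide, CC(C)=C[Mg]Br, and ZnCl2); tert-butyl hydroperoxide, CC(C)(C)OO
Why: Amino-alkoxide–zinc (Noyori-type) catalysed alkenylzinc 1,2-addition delivers the isobutenyl group to the Re face to give the (R)-alkoxide 5, and the alkoxide-directed titanium peroxide epoxidation then goes through the conformer that avoids A1,3 strain with the cis-methyl group, giving the threo (S,R) epoxy alcohol (known one-pot asymmetric alkenylation/directed epoxidation); the isolated vinyl group of the ether is not an allylic alcohol and is not epoxidised.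

Step 4
Reactants: 6 methyl 3-[(S)-[(2R)-3,3-dimethyloxiran-2-yl](hydroxy)methyl]-4-[(2-methylbut-3-en-2-yl)oxy]benzoate
Product: 8 methyl (2S,3S)-3-hydroxy-2-(2-hydroxypropan-2-yl)-7-(3-methylbut-2-en-1-yl)-2,3-dihydro-1-benzofuran-5-carboxylate, via ortho-prenyl phenoxide epoxy alcohol 7 (not isolated)
Conditions: K2CO3 (2 equiv), DMF (degassed), 110 °C, argon
Reagents that add atoms: none
Why: Proposed new method: a base-buffered "Claisen-unmasking cycloetherification" in which the O-(1,1-dimethylallyl) group acts as a traceless phenol mask that moves to carbon; the [3,3] shift to the only free ortho position (eased by the gem-dimethyl group) gives, after rearomatisation under carbonate, phenoxide 7 carrying the prenyl group, which at once opens the neighbouring epoxide at its secondary carbon by 5-exo-tet SN2 attack (inversion, R epoxide carbon becomes 2S; C3 untouched, hence the trans diol), while the basic medium suppresses the acid-type 6-endo attack at the tertiary carbon; the closest known reactions are the aromatic Claisen rearrangement of aryl 1,1-dimethylallyl ethers and the base-mediated closure of ortho-(2,3-epoxy-3-methylbutyl)phenols to 2-(2-hydroxypropan-2-yl)dihydrobenzofurans, which have not been coupled in this way.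

Step 5
Reactants: 8 methyl (2S,3S)-3-hydroxy-2-(2-hydroxypropan-2-yl)-7-(3-methylbut-2-en-1-yl)-2,3-dihydro-1-benzofuran-5-carboxylate; 9 2',4',6'-trihydroxyacetophenone (anhydrous)
Product: 11 5,7-dihydroxy-2-[(2S,3S)-3-hydroxy-2-(2-hydroxypropan-2-yl)-7-(3-methylbut-2-en-1-yl)-2,3-dihydro-1-benzofuran-5-yl]-4H-chromen-4-one, via 1,3-diketone 10 (not isolated)
Conditions: 9 (1.2 equiv), LiN(SiMe3)2 (7 equiv), THF, −78 °C to rt; then 8, rt to 50 °C; then AcOH (excess), 60 °C
Reagents that add atoms: none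
Why: Crossed Claisen condensation of the polylithiated acetophenone enolate with the aryl ester gives diketone 10 (the two alcohols ride along as alkoxides), and mild acid closes ring C by hemiketal formation and loss of water (Cushman-type polyanion flavone synthesis); ring A is symmetric so there is no regiochemical issue, and the two stereocenters are remote and untouched.

## Compound list

1 | methyl 3-formyl-4-hydroxybenzoate | COC(=O)c1ccc(O)c(C=O)c1 | starting material
2 | 3-chloro-3-methylbut-1-yne | CC(C)(Cl)C#C | starting material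
3 | methyl 3-formyl-4-[(2-methylbut-3-yn-2-yl)oxy]benzoate | COC(=O)c1ccc(OC(C)(C)C#C)c(C=O)c1 | intermediate
4 | methyl 3-formyl-4-[(2-methylbut-3-en-2-yl)oxy]benzoate | COC(=O)c1ccc(OC(C)(C)C=C)c(C=O)c1 | intermediate
5 | (2-methylprop-1-en-1-yl)zinc alkoxide of methyl 3-[(1R)-1-hydroxy-3-methylbut-2-en-1-yl]-4-[(2-methylbut-3-en-2-yl)oxy]benzoate | COC(=O)c1ccc(OC(C)(C)C=C)c(c1)[C@H](O[Zn]C=C(C)C)C=C(C)C | intermediate (not isolated)
6 | methyl 3-[(S)-[(2R)-3,3-dimethyloxiran-2-yl](hydroxy)methyl]-4-[(2-methylbut-3-en-2-yl)oxy]benzoate | COC(=O)c1ccc(OC(C)(C)C=C)c(c1)[C@H](O)[C@H]2OC2(C)C | intermediate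
7 | methyl 3-[(S)-[(2R)-3,3-dimethyloxiran-2-yl](hydroxy)methyl]-4-hydroxy-5-(3-methylbut-2-en-1-yl)benzoate (formed as its potassium phenoxide) | CC(C)=CCc1cc(C(=O)OC)cc(c1O)[C@H](O)[C@H]2OC2(C)C | intermediate (not isolated)
8 | methyl (2S,3S)-3-hydroxy-2-(2-hydroxypropan-2-yl)-7-(3-methylbut-2-en-1-yl)-2,3-dihydro-1-benzofuran-5-carboxylate | CC(C)=CCc1cc(C(=O)OC)cc2c1O[C@H](C(C)(C)O)[C@H]2O | intermediate
9 | 2',4',6'-trihydroxyacetophenone | CC(=O)c1c(O)cc(O)cc1O | starting material
10 | 1-[(2S,3S)-3-hydroxy-2-(2-hydroxypropan-2-yl)-7-(3-methylbut-2-en-1-yl)-2,3-dihydro-1-benzofuran-5-yl]-3-(2,4,6-trihydroxyphenyl)propane-1,3-dione | CC(C)=CCc1cc(C(=O)CC(=O)c3c(O)cc(O)cc3O)cc2c1O[C@H](C(C)(C)O)[C@H]2O | intermediate (not isolated)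
11 | 5,7-dihydroxy-2-[(2S,3S)-3-hydroxy-2-(2-hydroxypropan-2-yl)-7-(3-methylbut-2-en-1-yl)-2,3-dihydro-1-benzofuran-5-yl]-4H-chromen-4-one | CC(C)=CCc1cc(-c2cc(=O)c3c(O)cc(O)cc3o2)cc2c1O[C@H](C(C)(C)O)[C@H]2O | target

## Step count and risks

Total steps: 5. Longest linear sequence: 5 (1 → 3 → 4 → 6 → 8 → 11); 2 and 9 are bought.

**Step 4 (the proposed new step).** Risks are loss of the tertiary allyl group as isoprene instead of the [3,3] shift, 6-endo opening, or thermal damage to the epoxy alcohol. The fallback uses known chemistry only, sets out from 4 and comes back at 7 (and so 8). The Claisen rearrangement is run before the stereocenters exist (toluene, 110 °C) to give methyl 3-formyl-4-hydroxy-5-(3-methylbut-2-en-1-yl)benzoate F2. The phenol is capped with allyl bromide/K2CO3 in DMF to give methyl 3-formyl-5-(3-methylbut-2-en-1-yl)-4-(prop-2-en-1-yloxy)benzoate F3. The alkenylation/epoxidation of step 3 applied to F3 gives, through the zinc (R)-allylic alkoxide of the allyl ether F4, methyl 3-[(S)-[(2R)-3,3-dimethyloxiran-2-yl](hydroxy)methyl]-5-(3-methylbut-2-en-1-yl)-4-(prop-2-en-1-yloxy)benzoate F5. Pd(PPh3)4 with K2CO3 in MeOH at room temperature then removes the allyl group, and the phenoxide 7 so released closes to 8 under the same basic conditions.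

**Step 3.** Risks are loss of ee through residual magnesium halide or chelation by the ortho ether, Lewis-acid cleavage of the tertiary allyl ether, and titanium-mediated opening of the 3,3-disubstituted epoxide. The fallback sets out from 4 and comes back at 6. An asymmetric Nozaki–Hiyama–Kishi coupling of 4 with 1-bromo-2-methylprop-1-ene (CrCl2 with a chiral oxazoline–sulfonamide ligand, NiCl2(2,9-dimethyl-1,10-phenanthroline), Mn, Cp2ZrCl2, LiCl, MeCN) gives the isolated alcohol methyl 3-[(1R)-1-hydroxy-3-methylbut-2-en-1-yl]-4-[(2-methylbut-3-en-2-yl)oxy]benzoate F1. Its ee can be measured and raised before a separate threo-selective, hydroxyl-directed epoxidation (Ti(OiPr)4, t-BuOOH, CH2Cl2, −20 °C) to 6.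

**Step 5.** Risks are a sluggish condensation of the polyanion with the electron-rich ester and acid-promoted dehydration of the benzylic alcohol to a benzofuran during ring closure. The fallback sets out from 8 and comes back at 10. Both alcohols are silylated (Et3SiOTf, 2,6-lutidine, CH2Cl2) to give methyl (2S,3S)-7-(3-methylbut-2-en-1-yl)-3-[(triethylsilyl)oxy]-2-{2-[(triethylsilyl)oxy]propan-2-yl}-2,3-dihydro-1-benzofuran-5-carboxylate F6. Anhydrous ester cleavage with KOSiMe3 in THF gives the corresponding carboxylic acid F7. 1-Chloro-N,N,2-trimethylprop-1-en-1-amine under neutral conditions gives the acid chloride F8. C-acylation of the tetralithium salt of 9 (LiN(SiMe3)2, THF, −78 °C) with F8 gives the bis(triethylsilyl) ether of the 1,3-diketone F9. Buffered Bu4NF/AcOH removes the silyl groups to give 10, which is closed to 11 with AcOH as in step 5 (longer at room temperature if the benzylic alcohol proves sensitive).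

Further compounds

F1 | step 3 | methyl 3-[(1R)-1-hydroxy-3-methylbut-2-en-1-yl]-4-[(2-methylbut-3-en-2-yl)oxy]benzoate | COC(=O)c1ccc(OC(C)(C)C=C)c(c1)[C@H](O)C=C(C)C
F2 | step 4 | methyl 3-formyl-4-hydroxy-5-(3-methylbut-2-en-1-yl)benzoate | COC(=O)c1cc(CC=C(C)C)c(O)c(C=O)c1
F3 | step 4 | methyl 3-formyl-5-(3-methylbut-2-en-1-yl)-4-(prop-2-en-1-yloxy)benzoate | COC(=O)c1cc(CC=C(C)C)c(OCC=C)c(C=O)c1
F4 | step 4 | (2-methylprop-1-en-1-yl)zinc alkoxide of methyl 3-[(1R)-1-hydroxy-3-methylbut-2-en-1-yl]-5-(3-methylbut-2-en-1-yl)-4-(prop-2-en-1-yloxy)benzoate | COC(=O)c1cc(CC=C(C)C)c(OCC=C)c(c1)[C@H](O[Zn]C=C(C)C)C=C(C)C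
F5 | step 4 | methyl 3-[(S)-[(2R)-3,3-dimethyloxiran-2-yl](hydroxy)methyl]-5-(3-methylbut-2-en-1-yl)-4-(prop-2-en-1-yloxy)benzoate | COC(=O)c1cc(CC=C(C)C)c(OCC=C)c(c1)[C@H](O)[C@H]2OC2(C)C
F6 | step 5 | methyl (2S,3S)-7-(3-methylbut-2-en-1-yl)-3-[(triethylsilyl)oxy]-2-{2-[(triethylsilyl)oxy]propan-2-yl}-2,3-dihydro-1-benzofuran-5-carboxylate | CC(C)=CCc1cc(C(=O)OC)cc2c1O[C@H](C(C)(C)O[Si](CC)(CC)CC)[C@H]2O[Si](CC)(CC)CC
F7 | step 5 | (2S,3S)-7-(3-methylbut-2-en-1-yl)-3-[(triethylsilyl)oxy]-2-{2-[(triethylsilyl)oxy]propan-2-yl}-2,3-dihydro-1-benzofuran-5-carboxylic acid | CC(C)=CCc1cc(C(=O)O)cc2c1O[C@H](C(C)(C)O[Si](CC)(CC)CC)[C@H]2O[Si](CC)(CC)CC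
F8 | step 5 | (2S,3S)-7-(3-methylbut-2-en-1-yl)-3-[(triethylsilyl)oxy]-2-{2-[(triethylsilyl)oxy]propan-2-yl}-2,3-dihydro-1-benzofuran-5-carbonyl chloride | CC(C)=CCc1cc(C(=O)Cl)cc2c1O[C@H](C(C)(C)O[Si](CC)(CC)CC)[C@H]2O[Si](CC)(CC)CC
F9 | step 5 | 1-[(2S,3S)-7-(3-methylbut-2-en-1-yl)-3-[(triethylsilyl)oxy]-2-{2-[(triethylsilyl)oxy]propan-2-yl}-2,3-dihydro-1-benzofuran-5-yl]-3-(2,4,6-trihydroxyphenyl)propane-1,3-dione | CC(C)=CCc1cc(C(=O)CC(=O)c3c(O)cc(O)cc3O)cc2c1O[C@H](C(C)(C)O[Si](CC)(CC)CC)[C@H]2O[Si](CC)(CC)CC
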